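A neighbour of birch will run with less X, so I want one reckoning that serves both flasks: how much E has X given by the end?

    J + E → J.E (k1 = 0.016 /M/s)
    G + E → G.E (k2 = 0.44 /M/s)
    J → G (k3 = 0.0031 /s)
    X → E (k4 = 6.2 × 10⁻⁴ /s)

the same everywhere: time 50 min

| charge | J | X | remark |
|---|---|---|---|
| birch | 0.20 M | 2.50 equiv (fed, over 20 min) | all else is in the flask from the start; the feed brings no volume worth counting |
| elm | 0.20 M | 2.50 equiv | everything together at the start |
| cedar | 0.20 M (fed, over 20 min) | 2.50 equiv | all else is in the flask from the start; the feed brings no volume worth counting |

- the flask that comes out highest in amount of G.E, in percent of the J charged, or "all alike" when all lie within 1.5 percentage points (birch / elm / cedar / all alike)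
- G.E at the end, in percent of the J charged, birch
- G.E at the end, in percent of the J charged, elm
- G.E at the end, in percent of the J charged, cedar

1. X turns to E with a life of 26.9 min, and J turns to G with a life of 5.38 min, so J's life is shorter than X's.

2. Fed X arrives on average at mid-feed, so as a rough step I let birch's X start there. By the end 77.4% of it has become E, which is 1.94 per J charged. In elm and cedar X starts at once and gives 2.11. These exceed one, so J is the limiting reagent, and I take G.E as the charge less J.E.

3. Within one life of J, birch's feed has given 0.0672 of E per J charged and elm's X 0.453. Birch's J therefore meets less E than elm's, and I put birch ahead of elm.

4. In cedar J arrives among standing E. By the end of the feed X has given 1.31 while one charge of J has come in. I count the J fed during the last life of J, 0.269 of the charge, as still waiting for E, so about 0.581 of the charge stands as spare E. Against the step to G, that E takes a share 37.5% of J. I commit to cedar near 62.5% G.E.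

5. The weak link is step 2, because the feed is spread over 20 min, and I reforge it moment by moment. The delivered share, the part of an X charge fed over that time which has become E by the end, is 76.9%.

The forecast names birch, with 98.6% for birch, 92.5% for elm and 70% for cedar. For cedar it says “about one third is diverted”, and its figure stands above mine.

The flask comes out highest in birch: birch 99.1%, elm 93.3%, cedar 68.0%. Cedar's J.E is 32.0%, below my share.

The delivered share leaves 23.1% of the X in birch, and birch holds 23.1% after 50.0 min, beside 0.906% J.E. The neighbour of birch has 0.620 equiv of X on the same feed, so the same share delivers 0.477 of E per J charged, below one. That neighbour ends with 47.3% G.E and 52.5% G.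

Its constants come from no measurement; the rest is arithmetic.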